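**Retrosynthetic overview**
- The target acid comes from its tert-butyl ester; the C16 acetate is put on after a Negishi union (C12–C13) of a bicyclic alkylzinc with an (E)-enol tosylate that already fixes the side-chain alkene geometry.
- The bicyclic C12 iodide comes from a trans-decalone that already carries the exocyclic C8 methylene and the C5, C9 and C10 stereocentres.
- Key step (new): catalytic enantioselective enone-initiated, allylsilane-terminated bicyclization of an acyclic trienone; ring A forms first (C4–C5), ring B second (C9–C10), and loss of silicon gives C8=CH2.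
- The trienone comes from an allylic bromide and lithiated prenal dithiane (acyl anion); the bromide is assembled by Wittig, Johnson–Claisen and vinyl Grignard steps from 3-silyloxypropanal and (2-bromoallyl)trimethylsilane.

The enantiomer of the oxazaborolidinium ion in step 10 is chosen to expose the C4 face that leads to the (5R,9R,10R) series (ent-labdane numbering), as judged by the measured sense of induction.

**Route**

Step 1
Reactants: 1 3-[(tert-butyldimethylsilyl)oxy]propanal; 2 (2-bromoprop-2-en-1-yl)trimethylsilane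
Product: 4 rac-1-[(tert-butyldimethylsilyl)oxy]-4-[(trimethylsilyl)methyl]pent-4-en-3-ol, via vinylmagnesium bromide 3 (not isolated)
Conditions: 2, Mg, THF, 23 → 40 °C; then 1, −78 → 0 °C; aq. NH4Cl
Reagents that add atoms: magnesium, [Mg] (held only in intermediate 3)
Why: Grignard formation from the vinyl bromide and 1,2-addition to the aldehyde (Grignard reaction) give the 2-(silylmethyl)allylic alcohol, whose racemic carbinol centre is erased in step 2.

Step 2
Reactants: 4 rac-1-[(tert-butyldimethylsilyl)oxy]-4-[(trimethylsilyl)methyl]pent-4-en-3-ol; 5 triethyl orthoacetate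
Product: 7 ethyl (4Z)-7-[(tert-butyldimethylsilyl)oxy]-4-[(trimethylsilyl)methyl]hept-4-enoate, via mixed ketene acetal 6 (not isolated)
Conditions: 5 (6 equiv), EtCO2H (5 mol%), 138 °C, distil off EtOH
Reagents that add atoms: none
Why: Johnson orthoester Claisen rearrangement through a chair transition state with the CH2CH2OSi chain equatorial gives the trisubstituted alkene with the two carbon chains trans (4Z only because CH2SiMe3 outranks carbon), and the weak acid catalyst leaves the allylsilane intact.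

Step 3
Reactants: 7 ethyl (4Z)-7-[(tert-butyldimethylsilyl)oxy]-4-[(trimethylsilyl)methyl]hept-4-enoate
Product: 8 (4Z)-7-[(tert-butyldimethylsilyl)oxy]-4-[(trimethylsilyl)methyl]hept-4-enal
Conditions: i-Bu2AlH (1.05 equiv), CH2Cl2, −78 °C; aq. KNaC4H4O6 (potassium sodium tartrate)
Reagents that add atoms: none
Why: the tetrahedral aluminium hemiacetal formed from i-Bu2AlH is stable at −78 °C and releases the aldehyde on hydrolysis (partial ester reduction), the silyl ether and allylsilane being inert.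

Step 4
Reactants: 8 (4Z)-7-[(tert-butyldimethylsilyl)oxy]-4-[(trimethylsilyl)methyl]hept-4-enal; 9 ethyl 2-(triphenylphosphoranylidene)propanoate
Product: 10 ethyl (2E,6Z)-9-[(tert-butyldimethylsilyl)oxy]-2-methyl-6-[(trimethylsilyl)methyl]nona-2,6-dienoate
Conditions: 9 (1.3 equiv), CH2Cl2, 23 → 40 °C
Reagents that add atoms: none
Why: Wittig olefination with a stabilised α-methyl ylide gives the (2E)-trisubstituted enoate (typically above 95:5), which becomes the C5=C10 alkene of the cyclization substrate.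

Step 5
Reactants: 10 ethyl (2E,6Z)-9-[(tert-butyldimethylsilyl)oxy]-2-methyl-6-[(trimethylsilyl)methyl]nona-2,6-dienoate
Product: 11 (2E,6Z)-9-[(tert-butyldimethylsilyl)oxy]-2-methyl-6-[(trimethylsilyl)methyl]nona-2,6-dien-1-ol
Conditions: i-Bu2AlH (2.3 equiv), CH2Cl2, −78 → 0 °C; aq. KNaC4H4O6
Reagents that add atoms: none
Why: i-Bu2AlH reduces the conjugated ester in 1,2-fashion to the allylic alcohol without touching either alkene.

Step 6
Reactants: 11 (2E,6Z)-9-[(tert-butyldimethylsilyl)oxy]-2-methyl-6-[(trimethylsilyl)methyl]nona-2,6-dien-1-ol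
Product: 13 (2E,6Z)-1-bromo-9-[(tert-butyldimethylsilyl)oxy]-2-methyl-6-[(trimethylsilyl)methyl]nona-2,6-diene, via allylic mesylate 12 (not isolated)
Conditions: MsCl, Et3N, THF, −40 °C; then LiBr, 0 °C
Reagents that add atoms: lithium bromide, [Li+].[Br-]; methanesulfonyl chloride, CS(=O)(=O)Cl (held only in intermediate 12)
Why: mesylation followed by SN2 displacement with bromide under non-acidic conditions converts the primary allylic alcohol into the bromide with the E geometry kept and the allylsilane untouched.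

Step 7
Reactants: 14 3-methylbut-2-enal; 15 propane-1,3-dithiol
Product: 16 2-(2-methylprop-1-en-1-yl)-1,3-dithiane
Conditions: BF3·OEt2 (10 mol%), CH2Cl2, −20 → 0 °C
Reagents that add atoms: none
Why: Lewis-acid-catalysed thioacetalisation of the aldehyde, conjugate thiol addition being disfavoured at the fully substituted β-carbon.

Step 8
Reactants: 16 2-(2-methylprop-1-en-1-yl)-1,3-dithiane; 13 (2E,6Z)-1-bromo-9-[(tert-butyldimethylsilyl)oxy]-2-methyl-6-[(trimethylsilyl)methyl]nona-2,6-diene
Product: 18 2-[(2E,6Z)-9-[(tert-butyldimethylsilyl)oxy]-2-methyl-6-[(trimethylsilyl)methyl]nona-2,6-dien-1-yl]-2-(2-methylprop-1-en-1-yl)-1,3-dithiane, via 2-lithio-1,3-dithiane 17 (not isolated)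
Conditions: 16, n-BuLi, THF, −30 °C; then 13, −78 → −20 °C
Reagents that add atoms: butyllithium, [Li]CCCC (lithium held only in intermediate 17)
Why: Corey–Seebach umpolung alkylation, in which the lithiated alkenyl dithiane attacks the primary allylic bromide by SN2 at its α-carbon because the γ-terminus carries two methyl groups, so the E alkene is kept.

Step 9
Reactants: 18 2-[(2E,6Z)-9-[(tert-butyldimethylsilyl)oxy]-2-methyl-6-[(trimethylsilyl)methyl]nona-2,6-dien-1-yl]-2-(2-methylprop-1-en-1-yl)-1,3-dithiane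
Product: 19 (6E,10Z)-13-[(tert-butyldimethylsilyl)oxy]-2,6-dimethyl-10-[(trimethylsilyl)methyl]trideca-2,6,10-trien-4-one
Conditions: MeI (10 equiv), CaCO3 (5 equiv), MeCN/H2O 9:1, 40 °C
Reagents that add atoms: water, O
Why: S-methylation turns the dithiane into a leaving group and water delivers the ketone under carbonate-buffered neutral conditions (alkylative dithiane hydrolysis), which avoids acid- or base-induced migration of the skipped C6 alkene into conjugation.

Step 10
Reactants: 19 (6E,10Z)-13-[(tert-butyldimethylsilyl)oxy]-2,6-dimethyl-10-[(trimethylsilyl)methyl]trideca-2,6,10-trien-4-one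
Product: 21 (4aR,8R,8aR)-8-{2-[(tert-butyldimethylsilyl)oxy]ethyl}-4,4,8a-trimethyl-7-methylideneoctahydronaphthalen-2(1H)-one, via trimethylsilyl enol ether 20 (not isolated)
Conditions: tetrahydro-1-(2-methylphenyl)-3,3-diphenyl-1H,3H-pyrrolo[1,2-c][1,3,2]oxazaborole (20 mol%, whichever enantiomer leads to 21), HNTf2 (18 mol%), Ph3PO (20 mol%), CH2Cl2 (0.02 M), −78 → −40 °C; then 0.5 M HCl, THF, 0 °C
Reagents that add atoms: none
Why: Proposed new method: a catalytic enantioselective enone-initiated cation–olefin bicyclization terminated by an allylsilane, in which the cationic N-protonated oxazaborolidine binds the C2 carbonyl of 19 and makes C4 an incipient tertiary cation while its aryl groups shield one face, the (6E)-alkene then adds through a chair–chair array (C4–C5 closes ring A, anti addition across the E alkene puts H-5 trans to the C10 methyl), the (10Z)-allylsilane closes ring B (C9–C10) with the side chain equatorial and loses Me3Si+ to give the exocyclic C8 methylene, and silyl transfer to the boron enolate (relayed by Ph3PO) releases enol ether 20 and the catalyst, so the relative configuration follows from the alkene geometries and the absolute (5R,9R,10R) configuration from the open C4 face; the closest known reaction types are oxazaborolidinium-catalysed Mukaiyama–Michael and Diels–Alder reactions of enones and stoichiometric Lewis-acid-promoted allylsilane-terminated polyene cyclizations (intramolecular Sakurai additions).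

Step 11
Reactants: 21 (4aR,8R,8aR)-8-{2-[(tert-butyldimethylsilyl)oxy]ethyl}-4,4,8a-trimethyl-7-methylideneoctahydronaphthalen-2(1H)-one
Product: 22 (4aR,8R,8aR)-8-(2-hydroxyethyl)-4,4,8a-trimethyl-7-methylideneoctahydronaphthalen-2(1H)-one
Conditions: HF·pyridine, pyridine, THF, 0 → 23 °C
Reagents that add atoms: none
Why: fluoride-mediated cleavage of the primary silyl ether is mild enough for the ketone and the exocyclic alkene.

Step 12
Reactants: 22 (4aR,8R,8aR)-8-(2-hydroxyethyl)-4,4,8a-trimethyl-7-methylideneoctahydronaphthalen-2(1H)-one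
Product: 23 (4aR,8R,8aR)-8-(2-iodoethyl)-4,4,8a-trimethyl-7-methylideneoctahydronaphthalen-2(1H)-one
Conditions: I2, PPh3, imidazole, CH2Cl2, 0 → 23 °C
Reagents that add atoms: iodine, II
Why: Appel-type iodination through the alkoxyphosphonium ion converts the primary alcohol into the iodide by SN2 under neutral conditions.

Step 13
Reactants: 24 tert-butyl 4-chloro-3-oxobutanoate
Product: 25 tert-butyl 4-[(4-methoxyphenyl)methoxy]-3-oxobutanoate
Conditions: 4-methoxybenzyl alcohol, NaH (2.2 equiv), THF, 0 → 23 °C; aq. HCl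
Reagents that add atoms: 4-methoxybenzyl alcohol, COc1ccc(CO)cc1
Why: Williamson-type SN2 displacement of the chloride by the sodium alkoxide while the β-keto ester is held as its sodium enolate.

Step 14
Reactants: 25 tert-butyl 4-[(4-methoxyphenyl)methoxy]-3-oxobutanoate
Product: 26 tert-butyl (2E)-4-[(4-methoxyphenyl)methoxy]-3-[(4-methylbenzenesulfonyl)oxy]but-2-enoate
Conditions: TsCl, N-methylimidazole, Et3N, toluene, 0 °C
Reagents that add atoms: 4-methylbenzenesulfonyl chloride, Cc1ccc(cc1)S(=O)(=O)Cl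
Why: enol tosylation through the sulfonylimidazolium salt under non-chelating amine conditions gives the E enol tosylate (tosyloxy trans to the ester), which fixes the side-chain alkene geometry.

Step 15
Reactants: 23 (4aR,8R,8aR)-8-(2-iodoethyl)-4,4,8a-trimethyl-7-methylideneoctahydronaphthalen-2(1H)-one; 26 tert-butyl (2E)-4-[(4-methoxyphenyl)methoxy]-3-[(4-methylbenzenesulfonyl)oxy]but-2-enoate
Product: 28 tert-butyl (2Z)-4-[(4-methoxyphenyl)methoxy]-3-{2-[(1R,4aR,8aR)-5,5,8a-trimethyl-2-methylidene-7-oxodecahydronaphthalen-1-yl]ethyl}but-2-enoate, via alkylzinc iodide 27 (not isolated)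
Conditions: 23, Zn dust (activated), LiCl, THF, 40 °C; then 26 (1.3 equiv), Pd(OAc)2 (3 mol%), 2-dicyclohexylphosphino-2′,6′-dimethoxybiphenyl (6 mol%), THF, 23 → 40 °C
Reagents that add atoms: zinc, [Zn] (held only in intermediate 27)
Why: zinc insertion into the primary iodide tolerates the ketone, and Negishi cross-coupling (oxidative addition of zerovalent palladium into the ester-activated C–OTs bond, transmetalation, reductive elimination) proceeds with retention, so the new C12–C13 bond is trans to the ester and the descriptor changes from E to Z by priority only.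

Step 16
Reactants: 28 tert-butyl (2Z)-4-[(4-methoxyphenyl)methoxy]-3-{2-[(1R,4aR,8aR)-5,5,8a-trimethyl-2-methylidene-7-oxodecahydronaphthalen-1-yl]ethyl}but-2-enoate
Product: 30 tert-butyl (2Z)-4-(acetyloxy)-3-{2-[(1R,4aR,8aR)-5,5,8a-trimethyl-2-methylidene-7-oxodecahydronaphthalen-1-yl]ethyl}but-2-enoate, via hydroxy ester 29 (not isolated)
Conditions: DDQ (1.3 equiv), CH2Cl2/pH 7 phosphate buffer 10:1, 0 °C; then Ac2O, pyridine, DMAP (5 mol%), CH2Cl2, 0 °C
Reagents that add atoms: acetic anhydride, CC(=O)OC(C)=O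
Why: oxidative cleavage of the 4-methoxybenzyl ether by DDQ and immediate DMAP-catalysed acetylation of the primary allylic alcohol, the bulky tert-butyl ester slowing lactonisation of the cis hydroxy ester long enough for acylation.

Step 17
Reactants: 30 tert-butyl (2Z)-4-(acetyloxy)-3-{2-[(1R,4aR,8aR)-5,5,8a-trimethyl-2-methylidene-7-oxodecahydronaphthalen-1-yl]ethyl}but-2-enoate
Product: 31 (2Z)-4-(acetyloxy)-3-{2-[(1R,4aR,8aR)-5,5,8a-trimethyl-2-methylidene-7-oxodecahydronaphthalen-1-yl]ethyl}but-2-enoic acid (CNP0152461.1)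
Conditions: 85% aq. H3PO4 (10 equiv), toluene, 23 °C
Reagents that add atoms: none
Why: acid-mediated tert-butyl ester cleavage (loss of 2-methylpropene from the protonated ester) with aqueous phosphoric acid is mild enough to leave the acetate, the Z enoate and the exocyclic alkene untouched.

**Compound list**

1 | 3-[(tert-butyldimethylsilyl)oxy]propanal | O=CCCO[Si](C)(C)C(C)(C)C | starting material
2 | (2-bromoprop-2-en-1-yl)trimethylsilane | C=C(Br)C[Si](C)(C)C | starting material
3 | [3-(trimethylsilyl)prop-1-en-2-yl]magnesium bromide | C=C([Mg]Br)C[Si](C)(C)C | intermediate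
4 | rac-1-[(tert-butyldimethylsilyl)oxy]-4-[(trimethylsilyl)methyl]pent-4-en-3-ol (racemic) | CC(C)(C)[Si](C)(C)OCCC(O)C(=C)C[Si](C)(C)C | intermediate
5 | triethyl orthoacetate (1,1,1-triethoxyethane) | CC(OCC)(OCC)OCC | starting material
6 | mixed ketene acetal: 1-ethoxyethenyl ether of 4 | CCOC(=C)OC(CCO[Si](C)(C)C(C)(C)C)C(=C)C[Si](C)(C)C | intermediate
7 | ethyl (4Z)-7-[(tert-butyldimethylsilyl)oxy]-4-[(trimethylsilyl)methyl]hept-4-enoate | CCOC(=O)CC/C(C[Si](C)(C)C)=C/CCO[Si](C)(C)C(C)(C)C | intermediate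
8 | (4Z)-7-[(tert-butyldimethylsilyl)oxy]-4-[(trimethylsilyl)methyl]hept-4-enal | O=CCC/C(C[Si](C)(C)C)=C/CCO[Si](C)(C)C(C)(C)C | intermediate
9 | ethyl 2-(triphenylphosphoranylidene)propanoate | CCOC(=O)C(C)=P(c1ccccc1)(c1ccccc1)c1ccccc1 | starting material
10 | ethyl (2E,6Z)-9-[(tert-butyldimethylsilyl)oxy]-2-methyl-6-[(trimethylsilyl)methyl]nona-2,6-dienoate | CCOC(=O)/C(C)=C/CC/C(C[Si](C)(C)C)=C/CCO[Si](C)(C)C(C)(C)C | intermediate
11 | (2E,6Z)-9-[(tert-butyldimethylsilyl)oxy]-2-methyl-6-[(trimethylsilyl)methyl]nona-2,6-dien-1-ol | OC/C(C)=C/CC/C(C[Si](C)(C)C)=C/CCO[Si](C)(C)C(C)(C)C | intermediate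
12 | (2E,6Z)-9-[(tert-butyldimethylsilyl)oxy]-2-methyl-6-[(trimethylsilyl)methyl]nona-2,6-dien-1-yl methanesulfonate | CS(=O)(=O)OC/C(C)=C/CC/C(C[Si](C)(C)C)=C/CCO[Si](C)(C)C(C)(C)C | intermediate
13 | (2E,6Z)-1-bromo-9-[(tert-butyldimethylsilyl)oxy]-2-methyl-6-[(trimethylsilyl)methyl]nona-2,6-diene | BrC/C(C)=C/CC/C(C[Si](C)(C)C)=C/CCO[Si](C)(C)C(C)(C)C | intermediate
14 | 3-methylbut-2-enal | CC(C)=CC=O | starting material
15 | propane-1,3-dithiol | SCCCS | starting material
16 | 2-(2-methylprop-1-en-1-yl)-1,3-dithiane | CC(C)=CC1SCCCS1 | intermediate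
17 | 2-lithio-2-(2-methylprop-1-en-1-yl)-1,3-dithiane | [Li]C1(C=C(C)C)SCCCS1 | intermediate
18 | 2-[(2E,6Z)-9-[(tert-butyldimethylsilyl)oxy]-2-methyl-6-[(trimethylsilyl)methyl]nona-2,6-dien-1-yl]-2-(2-methylprop-1-en-1-yl)-1,3-dithiane | CC(C)=CC1(C/C(C)=C/CC/C(C[Si](C)(C)C)=C/CCO[Si](C)(C)C(C)(C)C)SCCCS1 | intermediate
19 | (6E,10Z)-13-[(tert-butyldimethylsilyl)oxy]-2,6-dimethyl-10-[(trimethylsilyl)methyl]trideca-2,6,10-trien-4-one | CC(C)=CC(=O)C/C(C)=C/CC/C(C[Si](C)(C)C)=C/CCO[Si](C)(C)C(C)(C)C | intermediate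
20 | tert-butyl(dimethyl){2-[(1R,4aR,8aS)-5,5,8a-trimethyl-2-methylidene-7-[(trimethylsilyl)oxy]-1,2,3,4,4a,5,8,8a-octahydronaphthalen-1-yl]ethoxy}silane (C2–C3 trimethylsilyl enol ether of 21, same spatial arrangement) | C=C1CC[C@@H]2C(C)(C)C=C(O[Si](C)(C)C)C[C@@]2(C)[C@@H]1CCO[Si](C)(C)C(C)(C)C | intermediate
21 | (4aR,8R,8aR)-8-{2-[(tert-butyldimethylsilyl)oxy]ethyl}-4,4,8a-trimethyl-7-methylideneoctahydronaphthalen-2(1H)-one | C=C1CC[C@@H]2C(C)(C)CC(=O)C[C@@]2(C)[C@@H]1CCO[Si](C)(C)C(C)(C)C | intermediate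
22 | (4aR,8R,8aR)-8-(2-hydroxyethyl)-4,4,8a-trimethyl-7-methylideneoctahydronaphthalen-2(1H)-one | C=C1CC[C@@H]2C(C)(C)CC(=O)C[C@@]2(C)[C@@H]1CCO | intermediate
23 | (4aR,8R,8aR)-8-(2-iodoethyl)-4,4,8a-trimethyl-7-methylideneoctahydronaphthalen-2(1H)-one | C=C1CC[C@@H]2C(C)(C)CC(=O)C[C@@]2(C)[C@@H]1CCI | intermediate
24 | tert-butyl 4-chloro-3-oxobutanoate | CC(C)(C)OC(=O)CC(=O)CCl | starting material
25 | tert-butyl 4-[(4-methoxyphenyl)methoxy]-3-oxobutanoate | CC(C)(C)OC(=O)CC(=O)COCc1ccc(OC)cc1 | intermediate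
26 | tert-butyl (2E)-4-[(4-methoxyphenyl)methoxy]-3-[(4-methylbenzenesulfonyl)oxy]but-2-enoate | COc1ccc(COC/C(OS(=O)(=O)c2ccc(C)cc2)=C\C(=O)OC(C)(C)C)cc1 | intermediate
27 | {2-[(1R,4aR,8aR)-5,5,8a-trimethyl-2-methylidene-7-oxodecahydronaphthalen-1-yl]ethyl}zinc iodide | C=C1CC[C@@H]2C(C)(C)CC(=O)C[C@@]2(C)[C@@H]1CC[Zn]I | intermediate
28 | tert-butyl (2Z)-4-[(4-methoxyphenyl)methoxy]-3-{2-[(1R,4aR,8aR)-5,5,8a-trimethyl-2-methylidene-7-oxodecahydronaphthalen-1-yl]ethyl}but-2-enoate | C=C1CC[C@@H]2C(C)(C)CC(=O)C[C@@]2(C)[C@@H]1CC/C(=C/C(=O)OC(C)(C)C)COCc1ccc(OC)cc1 | intermediate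
29 | tert-butyl (2Z)-4-hydroxy-3-{2-[(1R,4aR,8aR)-5,5,8a-trimethyl-2-methylidene-7-oxodecahydronaphthalen-1-yl]ethyl}but-2-enoate | C=C1CC[C@@H]2C(C)(C)CC(=O)C[C@@]2(C)[C@@H]1CC/C(=C/C(=O)OC(C)(C)C)CO | intermediate
30 | tert-butyl (2Z)-4-(acetyloxy)-3-{2-[(1R,4aR,8aR)-5,5,8a-trimethyl-2-methylidene-7-oxodecahydronaphthalen-1-yl]ethyl}but-2-enoate | C=C1CC[C@@H]2C(C)(C)CC(=O)C[C@@]2(C)[C@@H]1CC/C(=C/C(=O)OC(C)(C)C)COC(C)=O | intermediate
31 | (2Z)-4-(acetyloxy)-3-{2-[(1R,4aR,8aR)-5,5,8a-trimethyl-2-methylidene-7-oxodecahydronaphthalen-1-yl]ethyl}but-2-enoic acid; (13Z)-16-acetoxy-2-oxo-ent-labda-8(17),13-dien-15-oic acid | C=C1CC[C@@H]2C(C)(C)CC(=O)C[C@@]2(C)[C@@H]1CC/C(=C/C(=O)O)COC(C)=O | target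

**Step count and risk**

Total steps: 17. Longest linear sequence: 14 steps (steps 1–6, 8–12, 15–17).

The three steps most likely to fail:

Step 9 (dithiane unmasking). The alkylative hydrolysis may be slow, and the skipped enone 19 can slip into conjugation. Fallback: the carbonyl is made by rearrangement instead of by acyl-anion chemistry. Bromide 13 is coupled with 2-methylbut-3-yn-2-ol (CuI 10 mol%, K2CO3, Bu4NI cat., DMF, 23 °C) to give the skipped enynol (6E,10Z)-13-[(tert-butyldimethylsilyl)oxy]-2,6-dimethyl-10-[(trimethylsilyl)methyl]trideca-6,10-dien-3-yn-2-ol F1. F1 then undergoes a gold-catalysed Meyer–Schuster rearrangement ((Ph3P)AuNTf2 2 mol%, MeOH 1 equiv, toluene, 23 °C) directly to 19. This sets out from 13 and comes back at 19, so steps 7 to 9 are not needed.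

Step 10 (the proposed new cyclization). Possible failures are low reactivity of the β,β-disubstituted enone toward the chiral catalyst, a racemic background path through silyl triflimide, isomerisation of the enone, or low enantioselectivity. Fallback with known chemistry: 19 is cyclized with stoichiometric achiral MeAlCl2 (1.5 equiv, CH2Cl2, −78 °C, aqueous work-up). This is the established Lewis-acid-promoted enone-initiated, allylsilane-terminated cation–olefin cyclization. The trans ring fusion and equatorial side chain still follow from the alkene geometries, and the product is the racemate rac-(4aR,8R,8aR)-8-{2-[(tert-butyldimethylsilyl)oxy]ethyl}-4,4,8a-trimethyl-7-methylideneoctahydronaphthalen-2(1H)-one F2. F2 is resolved by preparative supercritical-fluid chromatography on amylose tris(3,5-dimethylphenylcarbamate), and the (4aR,8R,8aR) enantiomer is carried on. This sets out from 19 and comes back at 21.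

Step 16 (ether cleavage and acetylation through the lactonisation-prone cis hydroxy ester 29). If 29 closes to the butenolide faster than it is acetylated, the acetate is carried through the coupling so that no free hydroxy ester ever exists. Chloride 24 is treated with KOAc (AcOH cat., DMF, 23 °C) to give tert-butyl 4-(acetyloxy)-3-oxobutanoate F3. F3 is tosylated as in step 14 (TsCl, N-methylimidazole, Et3N, toluene, 0 °C) to give tert-butyl (2E)-4-(acetyloxy)-3-[(4-methylbenzenesulfonyl)oxy]but-2-enoate F4. F4 (1.5 equiv) is coupled with alkylzinc iodide 27 (made from 23 as in step 15) using the step 15 catalyst at 0 → 23 °C, so that fast transmetalation outruns loss of the allylic acetate; this gives 30 directly. This sets out from 24 and 23 and comes back at 30.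

**Further compounds**

F1 | step 9 | (6E,10Z)-13-[(tert-butyldimethylsilyl)oxy]-2,6-dimethyl-10-[(trimethylsilyl)methyl]trideca-6,10-dien-3-yn-2-ol | CC(C)(O)C#CC/C(C)=C/CC/C(C[Si](C)(C)C)=C/CCO[Si](C)(C)C(C)(C)C
F2 | step 10 | rac-(4aR,8R,8aR)-8-{2-[(tert-butyldimethylsilyl)oxy]ethyl}-4,4,8a-trimethyl-7-methylideneoctahydronaphthalen-2(1H)-one (1:1 mixture of both enantiomers) | C=C1CC[C@@H]2C(C)(C)CC(=O)C[C@@]2(C)[C@@H]1CCO[Si](C)(C)C(C)(C)C.C=C1CC[C@H]2C(C)(C)CC(=O)C[C@]2(C)[C@H]1CCO[Si](C)(C)C(C)(C)C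
F3 | step 16 | tert-butyl 4-(acetyloxy)-3-oxobutanoate | CC(=O)OCC(=O)CC(=O)OC(C)(C)C
F4 | step 16 | tert-butyl (2E)-4-(acetyloxy)-3-[(4-methylbenzenesulfonyl)oxy]but-2-enoate | CC(=O)OC/C(OS(=O)(=O)c1ccc(C)cc1)=C\C(=O)OC(C)(C)C
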